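**Retrosynthetic overview**
1. The target is cut at the O–C4 bond of the benzene ring into methyl (E)-3-[4-bromo-3-[(E)-3-hydroxy-3-methylbut-1-enyl]phenyl]acrylate and (S)-3-acetoxybutanoic acid, joined by nickel-catalysed O-arylation of the carboxylate under paired electrolysis. This C4–O bond lies para to C1 (methyl acrylate arm) and ortho to C3 ((E)-3-hydroxy-3-methylbut-1-enyl arm). Making it from a C4–Br bond avoids both the free phenol, which can close onto the side chain to a 2,2-dimethylchromene, and any activated acyl derivative of the beta-acetoxy acid, which loses acetate easily.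
2. The aryl bromide comes from an iodide-selective Heck reaction at C1 with methyl acrylate, preceded by MeMgBr 1,2-addition to an enone and a Wittig reaction of 2-bromo-5-iodobenzaldehyde with the acetonylidene ylide.
3. The acid comes from tert-butyl (S)-3-hydroxybutanoate by acetylation and acidolysis; this chiral-pool ester supplies the only stereocenter.
4. No ring is formed anywhere in the route; the benzene ring is bought with the benzaldehyde.

Key step: step 6

Remark: the single stereocenter (C3 of the butanoyl chain) is read as S and both side-chain double bonds as E. The methyl addition is placed before the Heck reaction so that no ester is present when the Grignard reagent is used, and the tert-butyl ester is used as the chiral-pool source so that the acid is released without base.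

**Step 1**
Reactants: 1 2-bromo-5-iodobenzaldehyde; 2 1-(triphenylphosphoranylidene)propan-2-one
Product: 3 (E)-4-(2-bromo-5-iodophenyl)but-3-en-2-one
Conditions: 2 (1.2 equiv), toluene, 90 °C
Reagents that add atoms: none
Why: Wittig reaction of a ketone-stabilised ylide with an aryl aldehyde, which is expected to be E-selective and leaves both aryl halides untouched; no stereocenter is formed.

**Step 2**
Reactants: 3 (E)-4-(2-bromo-5-iodophenyl)but-3-en-2-one
Product: 4 (E)-4-(2-bromo-5-iodophenyl)-2-methylbut-3-en-2-ol
Conditions: MeMgBr (1.3 equiv), THF, −78 to −20 °C; then H2O, 0 °C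
Reagents that add atoms: methylmagnesium bromide, C[Mg]Br
Why: Grignard 1,2-addition of the hard methylmagnesium reagent to the carbonyl carbon of the aryl-conjugated methyl ketone, at a temperature where halogen–magnesium exchange at the aryl iodide is negligible; the new carbinol carbon carries two methyl groups and is not a stereocenter.

**Step 3**
Reactants: 4 (E)-4-(2-bromo-5-iodophenyl)-2-methylbut-3-en-2-ol; 5 methyl acrylate
Product: 6 methyl (E)-3-[4-bromo-3-[(E)-3-hydroxy-3-methylbut-1-enyl]phenyl]acrylate
Conditions: 5 (1.5 equiv), Pd(OAc)2 (3 mol%), n-Bu4NCl, NaHCO3, DMF, 50 °C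
Reagents that add atoms: none
Why: Mizoroki–Heck reaction under ligand-free Jeffery conditions, in which zerovalent palladium should insert only into the C–I bond at 50 °C and the monosubstituted electron-poor acrylate should react far faster than the hindered 1,2-disubstituted styrenyl double bond, syn insertion and syn beta-hydride elimination giving the E cinnamate.

**Step 4**
Reactants: 7 tert-butyl (S)-3-hydroxybutanoate
Product: 8 tert-butyl (S)-3-acetoxybutanoate
Conditions: Ac2O (1.5 equiv), pyridine, DMAP (5 mol%), CH2Cl2, 0 °C to rt
Reagents that add atoms: acetic anhydride, CC(=O)OC(C)=O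
Why: DMAP-catalysed O-acetylation of a secondary alcohol, which does not break the C–O bond at the stereocenter, so the S configuration is retained; the alpha hydrogens of the tert-butyl ester are too weakly acidic for pyridine to eliminate acetate.

**Step 5**
Reactants: 8 tert-butyl (S)-3-acetoxybutanoate
Product: 9 (S)-3-acetoxybutanoic acid
Conditions: TFA/CH2Cl2 (1:4), 0 °C to rt; evaporate, toluene azeotrope
Reagents that add atoms: none
Why: Acidolysis of the tert-butyl ester (loss of the tert-butyl cation as 2-methylpropene) frees the acid without any base, so the beta-acetoxy group cannot be eliminated and the secondary acetate and the stereocenter are unaffected.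

**Step 6**
Reactants: 6 methyl (E)-3-[4-bromo-3-[(E)-3-hydroxy-3-methylbut-1-enyl]phenyl]acrylate; 9 (S)-3-acetoxybutanoic acid
Product: 10 methyl (E)-3-[4-[(S)-3-acetoxybutanoyloxy]-3-[(E)-3-hydroxy-3-methylbut-1-enyl]phenyl]acrylate (target)
Conditions: 9 (2.0 equiv), DBU (1.8 equiv), NiBr2·DME (10 mol%), 4,4'-di-tert-butyl-2,2'-bipyridine (10 mol%), n-Bu4NBr (0.1 M), DMA, rt, undivided cell, reticulated vitreous carbon anode, nickel-foam cathode, constant current 4 mA, N2, dark; pH 7 buffer work-up, chromatography on neutral silica
Reagents that add atoms: none
Why: At the cathode the divalent nickel–bipyridine precatalyst is reduced to a low-valent species that undergoes oxidative addition into the C4–Br bond of 6, which is electron-poor because the acrylate sits para to it; the carboxylate of 9 (present as its DBU-H+ salt) then displaces bromide on the divalent aryl nickel, one-electron oxidation at the anode raises this complex to trivalent nickel, and C(aryl)–O reductive elimination releases 10 and monovalent nickel, so cathodic and anodic events are paired and no sacrificial reductant or oxidant is consumed. The closest known reaction type is the nickel/bipyridine-catalysed O-arylation of aliphatic carboxylic acids by aryl bromides under paired electrolysis (the electrochemical counterpart of the photosensitised nickel esterification), applied here to an ortho-alkenyl bromide. The step forms the aryl C4–O bond only: no ring is closed and no stereocenter is created, and the S center of 9 is carried through because the acid reacts as a carboxylate whose alpha hydrogens are not acidic. Two selectivities are needed: the carboxylate must be arylated in preference to the tertiary hydroxyl, which is secured because the hindered tertiary alcohol binds nickel poorly and the E double bond points it away from C4, ruling out closure to a 2,2-dimethyl-2H-chromene; and the beta-acetoxy aryl ester must survive, which is secured by keeping DBU below the amount of acid so that nothing more basic than carboxylate is present to start an E1cB loss of acetate. Electrolysis in the dark is preferred to the photosensitised variant because a triplet sensitiser would be expected to isomerise the two E styrenyl double bonds.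

**Compound list**
1 | 2-bromo-5-iodobenzaldehyde | O=Cc1cc(I)ccc1Br | starting material
2 | 1-(triphenylphosphoranylidene)propan-2-one | CC(=O)C=P(c1ccccc1)(c1ccccc1)c1ccccc1 | starting material
3 | (E)-4-(2-bromo-5-iodophenyl)but-3-en-2-one | CC(=O)/C=C/c1cc(I)ccc1Br | intermediate
4 | (E)-4-(2-bromo-5-iodophenyl)-2-methylbut-3-en-2-ol | CC(C)(O)/C=C/c1cc(I)ccc1Br | intermediate
5 | methyl acrylate | C=CC(=O)OC | starting material
6 | methyl (E)-3-[4-bromo-3-[(E)-3-hydroxy-3-methylbut-1-enyl]phenyl]acrylate | COC(=O)/C=C/c1ccc(Br)c(/C=C/C(C)(C)O)c1 | intermediate
7 | tert-butyl (S)-3-hydroxybutanoate | CC(C)(C)OC(=O)C[C@H](C)O | starting material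
8 | tert-butyl (S)-3-acetoxybutanoate | CC(C)(C)OC(=O)C[C@H](C)OC(C)=O | intermediate
9 | (S)-3-acetoxybutanoic acid | OC(=O)C[C@H](C)OC(C)=O | intermediate
10 | methyl (E)-3-[4-[(S)-3-acetoxybutanoyloxy]-3-[(E)-3-hydroxy-3-methylbut-1-enyl]phenyl]acrylate | COC(=O)/C=C/c1ccc(OC(=O)C[C@H](C)OC(C)=O)c(/C=C/C(C)(C)O)c1 | target

**Step count**
Total steps: 6. Longest linear sequence: 4 steps (steps 1, 2, 3 and 6); the acid branch (steps 4 and 5) joins at step 6.

**Steps most likely to fail**

Step 6 (key coupling). The hindered ortho-alkenyl aryl nickel may undergo hydrodebromination or biaryl homocoupling faster than carboxylate exchange and reductive elimination. The cinnamate may also be reduced at the cathode, or acetate may be lost from the product during the run. The fallback makes the same C4–O bond from the oxygen side by known chemistry. Setting out from 6, Miyaura borylation (bis(pinacolato)diboron, Pd(dppf)Cl2, KOAc, 1,4-dioxane, 80 °C) should give the pinacol boronate methyl (E)-3-[3-[(E)-3-hydroxy-3-methylbut-1-enyl]-4-(4,4,5,5-tetramethyl-1,3,2-dioxaborolan-2-yl)phenyl]acrylate F1. Oxidation with 30% aqueous H2O2 and NaHCO3 in THF/H2O at 0 °C should give the phenol methyl (E)-3-[4-hydroxy-3-[(E)-3-hydroxy-3-methylbut-1-enyl]phenyl]acrylate F2. F2 is kept cold and neutral and used at once, since acid would ionise the tertiary allylic alcohol and close the chromene. Steglich esterification of F2 with acid 9 (N,N'-diisopropylcarbodiimide, 5 mol% DMAP, CH2Cl2, −20 °C) comes back to the route at 10.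

Step 3 (Heck reaction). Halide selectivity may be lost, with oxidative addition at C–Br once the iodide runs low, or the styrenyl double bond may be arylated. The fallback replaces the palladium coupling by halogen–metal exchange and olefination. Setting out from 4, i-PrMgCl·LiCl (2.2 equiv, THF, −20 °C; the first equivalent deprotonates the hydroxyl, the second exchanges only the iodide) followed by DMF and aqueous work-up should give 4-bromo-3-[(E)-3-hydroxy-3-methylbut-1-enyl]benzaldehyde F3. Wittig reaction of F3 with methyl (triphenylphosphoranylidene)acetate (CH2Cl2, rt) should give the E cinnamate and comes back to the route at 6.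

Step 2 (methyl addition). The methyl ketone may be enolised, or conjugate addition may compete, leaving enone or giving the 1,4-adduct. The fallback builds the carbinol side chain by olefin metathesis instead of carbonyl addition. Setting out from 1, Wittig methylenation (Ph3PCH3Br, KOt-Bu, THF, 0 °C) should give 1-bromo-2-ethenyl-4-iodobenzene F4. Cross-metathesis of F4 with 2-methylbut-3-en-2-ol (3 equiv, second-generation Hoveyda–Grubbs catalyst, CH2Cl2, 40 °C) should give the E allylic alcohol and comes back to the route at 4, bypassing 3.

**Further compounds**
F1 | step 6 | methyl (E)-3-[3-[(E)-3-hydroxy-3-methylbut-1-enyl]-4-(4,4,5,5-tetramethyl-1,3,2-dioxaborolan-2-yl)phenyl]acrylate | COC(=O)/C=C/c1ccc(B2OC(C)(C)C(C)(C)O2)c(/C=C/C(C)(C)O)c1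
F2 | step 6 | methyl (E)-3-[4-hydroxy-3-[(E)-3-hydroxy-3-methylbut-1-enyl]phenyl]acrylate | COC(=O)/C=C/c1ccc(O)c(/C=C/C(C)(C)O)c1
F3 | step 3 | 4-bromo-3-[(E)-3-hydroxy-3-methylbut-1-enyl]benzaldehyde | O=Cc1ccc(Br)c(/C=C/C(C)(C)O)c1
F4 | step 2 | 1-bromo-2-ethenyl-4-iodobenzene | C=Cc1cc(I)ccc1Br
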